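**Retrosynthetic overview**

1. The target is a 3,6''-linked flavone–flavanone (flavone: atoms C2–C8a, rings A/C/B; flavanone: atoms C2''–C8a'', benzo ring D, pyranone ring E, aryl ring F). After removal of four O-benzyl groups, ring E is opened at C3''–C4'' and at O1''–C8a''. This gives an aroyl fluoride with fluorine on C8a'' and a three-atom C3''–C2''–O1'' piece, the β-oxido alkyllithium from an (S)-2-iodo-1-arylethanol whose carbinol centre (the later C2'') comes from a CBS reduction.
2. Enabling feature: in ring D the carbonyl carbon C4'' sits on C4a'', ortho to C8a'', while both ring-D oxygens (on C5'' and C7'') are meta to C8a''. A fluoride on C8a'' is therefore activated by the C4'' carbonyl and not deactivated by the oxygens, so C4''/C8a'' form a 1,3-dielectrophile matching the 1,3-dinucleophile C3''/O1''. A leaving group on C8a'' alone also fixes the 6''-linkage (no 8''-isomer).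
3. The C3–C6'' biaryl bond (four ortho substituents) is cut next: Negishi coupling of a flavon-3-ylzinc chloride with a ring-D aryl iodide. The ring-D formyl group is afterwards oxidised to the acid and converted into the acyl fluoride.
4. The ring-D pattern comes from 5-fluororesorcinol by formylation (brings in C4'') and chelate-directed iodination between the two hydroxyls (C6''). Rings A/C come from 2',6'-dihydroxy-4'-methoxyacetophenone and 4-methoxybenzoyl chloride (diketone, cyclodehydration).
5. Order of ring formation: ring C (step 5), union of rings C and D (step 7), ring E (step 12). Rings A, B, D and F are bought as arenes.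

Key step: step 12

Remark: the C3–C6'' axis has four ortho substituents but is not defined in the target SMILES; it is treated as configurationally unassigned, so the biaryl compounds may be mixtures of rotamers about this axis.

**Step 1**
Reactants: 1 5-fluorobenzene-1,3-diol (5-fluororesorcinol)
Product: 2 2-fluoro-4,6-dihydroxybenzaldehyde
Conditions: POCl3, DMF, MeCN, −15 → 25 °C; then H2O, 50 °C
Reagents that add atoms: N,N-dimethylformamide, CN(C)C=O; water, O
Why: Vilsmeier–Haack formylation of a resorcinol goes para to one hydroxyl and ortho to the other (the carbon between the two hydroxyls is the slower site), which places the formyl carbon (later C4'') next to the fluorine-bearing carbon (later C8a'').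

**Step 2**
Reactants: 2 2-fluoro-4,6-dihydroxybenzaldehyde
Product: 3 6-fluoro-2,4-dihydroxy-3-iodobenzaldehyde
Conditions: I2 (0.4 equiv), HIO3 (0.2 equiv), EtOH/H2O, 25–35 °C
Reagents that add atoms: iodine, II; iodic acid, OI(=O)=O
Why: Electrophilic aromatic iodination of a 2,4-dihydroxyaryl carbonyl compound, in which the hydrogen-bonded chelate makes the carbon between the two hydroxyls the usual site of attack, while the only other free carbon is flanked by fluorine.

**Step 3**
Reactants: 3 6-fluoro-2,4-dihydroxy-3-iodobenzaldehyde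
Product: 4 2,4-bis(benzyloxy)-6-fluoro-3-iodobenzaldehyde
Conditions: BnBr (2.4 equiv), K2CO3, DMF, 50 °C
Reagents that add atoms: benzyl bromide, BrCc1ccccc1
Why: Williamson ether synthesis on both phenols, giving ethers that tolerate organozinc and organolithium reagents and leave by hydrogenolysis at the end.

**Step 4**
Reactants: 5 1-(2,6-dihydroxy-4-methoxyphenyl)ethanone; 6 4-methoxybenzoyl chloride
Product: 7 1-(2,6-dihydroxy-4-methoxyphenyl)-3-(4-methoxyphenyl)propane-1,3-dione
Conditions: LiN(SiMe3)2 (4.2 equiv), THF, −78 → −10 °C; then 6, −78 → 25 °C; aq. HCl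
Reagents that add atoms: none
Why: Claisen-type C-acylation of the ketone enolate within the lithium polyanion (first half of a Baker–Venkataraman-type flavone synthesis), the enolate carbon being the most nucleophilic site so that the phenols need no protection.

**Step 5**
Reactants: 7 1-(2,6-dihydroxy-4-methoxyphenyl)-3-(4-methoxyphenyl)propane-1,3-dione
Product: 8 5-hydroxy-7-methoxy-2-(4-methoxyphenyl)-4H-chromen-4-one
Conditions: H2SO4 (cat.), AcOH, 95 °C
Reagents that add atoms: none
Why: Acid-catalysed cyclodehydration of an ortho-hydroxyaryl 1,3-diketone to the chromone (ring C), the two phenols being equivalent so that only one flavone can form.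

**Step 6**
Reactants: 8 5-hydroxy-7-methoxy-2-(4-methoxyphenyl)-4H-chromen-4-one
Product: 9 5-(benzyloxy)-7-methoxy-2-(4-methoxyphenyl)-4H-chromen-4-one
Conditions: BnBr, K2CO3, DMF, 80 °C
Reagents that add atoms: benzyl bromide, BrCc1ccccc1
Why: Williamson etherification of the chelated 5-hydroxyl (hence the heating), which removes the only acidic proton before the organometallic steps 7 and 12.

**Step 7**
Reactants: 9 5-(benzyloxy)-7-methoxy-2-(4-methoxyphenyl)-4H-chromen-4-one; 4 2,4-bis(benzyloxy)-6-fluoro-3-iodobenzaldehyde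
Product: 12 2,4-bis(benzyloxy)-3-[5-(benzyloxy)-7-methoxy-2-(4-methoxyphenyl)-4-oxo-4H-chromen-3-yl]-6-fluorobenzaldehyde, via 3-lithioflavone 10 (not isolated), via flavon-3-ylzinc chloride 11 (not isolated)
Conditions: LiN(iPr)2 (1.15 equiv), THF, −78 °C; ZnCl2 (1.3 equiv), −78 → 25 °C; then 4, Pd2(dba)3 (2.5 mol%), RuPhos (2-dicyclohexylphosphino-2',6'-diisopropoxybiphenyl, 10 mol%), THF/NMP, 70 °C
Reagents that add atoms: none
Why: Lithiation of the flavone at C3 (its only vinylic C–H, alpha to the carbonyl), transmetalation to zinc and Negishi coupling with the di-ortho-alkoxy aryl iodide, a bond type for which bulky dialkylbiarylphosphine palladium catalysts are the established answer; the hindered, non-enolisable aldehyde should be tolerated by the arylzinc, and no stereocenter is formed.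

**Step 8**
Reactants: 12 2,4-bis(benzyloxy)-3-[5-(benzyloxy)-7-methoxy-2-(4-methoxyphenyl)-4-oxo-4H-chromen-3-yl]-6-fluorobenzaldehyde
Product: 13 2,4-bis(benzyloxy)-3-[5-(benzyloxy)-7-methoxy-2-(4-methoxyphenyl)-4-oxo-4H-chromen-3-yl]-6-fluorobenzoic acid
Conditions: NaClO2, NaH2PO4, 2-methylbut-2-ene, t-BuOH/THF/H2O, 25 °C
Reagents that add atoms: sodium chlorite, [Na+].[O-]Cl=O
Why: Pinnick oxidation takes the aldehyde to the acid under buffered conditions that leave benzyl ethers, the aryl fluoride and the chromone untouched.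

**Step 9**
Reactants: 13 2,4-bis(benzyloxy)-3-[5-(benzyloxy)-7-methoxy-2-(4-methoxyphenyl)-4-oxo-4H-chromen-3-yl]-6-fluorobenzoic acid
Product: 14 2,4-bis(benzyloxy)-3-[5-(benzyloxy)-7-methoxy-2-(4-methoxyphenyl)-4-oxo-4H-chromen-3-yl]-6-fluorobenzoyl fluoride
Conditions: Et2NSF3 (1.2 equiv), CH2Cl2, 0 °C
Reagents that add atoms: diethylaminosulfur trifluoride, CCN(CC)S(F)(F)F
Why: Deoxyfluorination of a carboxylic acid to the acyl fluoride, an isolable and sterically small acyl donor suited to the di-ortho-substituted carbonyl carbon, the vinylogous-ester chromone carbonyl not being fluorinated at 0 °C.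

**Step 10**
Reactants: 15 1-[4-(benzyloxy)phenyl]-2-bromoethanone
Product: 16 (1S)-1-[4-(benzyloxy)phenyl]-2-bromoethanol
Conditions: (S)-1-methyl-3,3-diphenyltetrahydro-1H,3H-pyrrolo[1,2-c][1,3,2]oxazaborole ((S)-Me-CBS, 10 mol%), BH3·SMe2 (0.7 equiv), THF, 0 °C; MeOH
Reagents that add atoms: none
Why: Corey–Bakshi–Shibata reduction, in which the oxazaborolidine–borane complex binds the ketone with the aryl group as the large substituent and delivers hydride to one face; the (S)-catalyst should give the (S)-halohydrin, which has the spatial arrangement needed for (R)-C2''.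

**Step 11**
Reactants: 16 (1S)-1-[4-(benzyloxy)phenyl]-2-bromoethanol
Product: 17 (1S)-1-[4-(benzyloxy)phenyl]-2-iodoethanol
Conditions: NaI (3 equiv), acetone, 25 °C, dark
Reagents that add atoms: sodium iodide, [Na+].[I-]
Why: Finkelstein exchange (SN2 at the primary carbon, the carbinol centre untouched) provides the iodide needed for clean iodine–lithium exchange.

**Step 12**
Reactants: 17 (1S)-1-[4-(benzyloxy)phenyl]-2-iodoethanol; 14 2,4-bis(benzyloxy)-3-[5-(benzyloxy)-7-methoxy-2-(4-methoxyphenyl)-4-oxo-4H-chromen-3-yl]-6-fluorobenzoyl fluoride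
Product: 20 (2R)-5,7-bis(benzyloxy)-6-[5-(benzyloxy)-7-methoxy-2-(4-methoxyphenyl)-4-oxo-4H-chromen-3-yl]-2-[4-(benzyloxy)phenyl]chroman-4-one, via β-oxido alkyllithium 18 (not isolated), via lithium aldolate 19 (not isolated)
Conditions: 17, t-BuLi (3.0 equiv), Et2O/pentane, −78 °C; cannulated into 14, THF, −78 °C; then DMPU, −78 → 0 °C; AcOH quench
Reagents that add atoms: none
Why: Proposed new method: iodine–lithium exchange on the lithium alkoxide of 17 gives the β-oxido alkyllithium 18 (a dianion class that survives at −78 °C because Li2O is a poor leaving group), whose carbanion C3'' acylates the acyl fluoride carbon C4'' of 14 to give aldolate 19, and the alkoxide O1'' of 19 then displaces the fluoride on C8a'' by addition–elimination, now activated by the new ortho ketone; the closest known reactions are the one-pot enolate C-acylation/fluoride displacement of 2-fluorobenzoyl halides that gives chromones and the addition of β-oxido alkyllithiums to carbonyl electrophiles. Ring E is closed by a six-membered exo-type addition–elimination at the sp2 carbon C8a'' (Meisenheimer intermediate stabilised by the C4'' carbonyl), the C3''–C4'' bond having been made intermolecularly just before. No stereocenter is created: C2'' comes from the CBS reduction of step 10 and none of its bonds is touched, so (S)-17 maps onto (2''R)-20 (the descriptor changes only because the CIP ranks change). Chemoselectivity for the acyl fluoride over the chromone carbonyl is expected from inverse addition at −78 °C, the far higher electrophilicity of the acyl fluoride and the shielding of the vinylogous-ester carbonyl C4 by the peri benzyloxy group and the doubly ortho-substituted aryl group on C3; regioselectivity (6''- and not 8''-linkage) is fixed because only C8a'' carries a leaving group while the oxygen on C5'' is benzylated. Because both leaving groups are fluoride, the mixture is neutral once LiF has formed, which should spare the flavanone from base-induced ring opening and racemisation.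

**Step 13**
Reactants: 20 (2R)-5,7-bis(benzyloxy)-6-[5-(benzyloxy)-7-methoxy-2-(4-methoxyphenyl)-4-oxo-4H-chromen-3-yl]-2-[4-(benzyloxy)phenyl]chroman-4-one
Product: 21 (2R)-5,7-dihydroxy-6-[5-hydroxy-7-methoxy-2-(4-methoxyphenyl)-4-oxo-4H-chromen-3-yl]-2-(4-hydroxyphenyl)chroman-4-one
Conditions: H2 (1 atm), Pd/C, EtOAc/MeOH, 25 °C
Reagents that add atoms: none
Why: Catalytic hydrogenolysis of the four benzyl ethers under neutral conditions, which should leave the methyl ethers and the tetrasubstituted chromone double bond alone and avoid both racemisation at C2'' and acid- or base-induced 6''-to-8'' isomerisation.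

**Compound list**

1 | 5-fluorobenzene-1,3-diol | Oc1cc(O)cc(F)c1 | starting material
2 | 2-fluoro-4,6-dihydroxybenzaldehyde | O=Cc1c(F)cc(O)cc1O | intermediate
3 | 6-fluoro-2,4-dihydroxy-3-iodobenzaldehyde | O=Cc1c(F)cc(O)c(I)c1O | intermediate
4 | 2,4-bis(benzyloxy)-6-fluoro-3-iodobenzaldehyde | O=Cc1c(F)cc(OCc2ccccc2)c(I)c1OCc1ccccc1 | intermediate
5 | 1-(2,6-dihydroxy-4-methoxyphenyl)ethanone | CC(=O)c1c(O)cc(OC)cc1O | starting material
6 | 4-methoxybenzoyl chloride | COc1ccc(C(=O)Cl)cc1 | starting material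
7 | 1-(2,6-dihydroxy-4-methoxyphenyl)-3-(4-methoxyphenyl)propane-1,3-dione | COc1ccc(C(=O)CC(=O)c2c(O)cc(OC)cc2O)cc1 | intermediate
8 | 5-hydroxy-7-methoxy-2-(4-methoxyphenyl)-4H-chromen-4-one | COc1ccc(-c2cc(=O)c3c(O)cc(OC)cc3o2)cc1 | intermediate
9 | 5-(benzyloxy)-7-methoxy-2-(4-methoxyphenyl)-4H-chromen-4-one | COc1ccc(-c2cc(=O)c3c(OCc4ccccc4)cc(OC)cc3o2)cc1 | intermediate
10 | [5-(benzyloxy)-7-methoxy-2-(4-methoxyphenyl)-4-oxo-4H-chromen-3-yl]lithium (not isolated) | COc1ccc(-c2oc3cc(OC)cc(OCc4ccccc4)c3c(=O)c2[Li])cc1 | intermediate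
11 | chloro[5-(benzyloxy)-7-methoxy-2-(4-methoxyphenyl)-4-oxo-4H-chromen-3-yl]zinc (not isolated) | COc1ccc(-c2oc3cc(OC)cc(OCc4ccccc4)c3c(=O)c2[Zn]Cl)cc1 | intermediate
12 | 2,4-bis(benzyloxy)-3-[5-(benzyloxy)-7-methoxy-2-(4-methoxyphenyl)-4-oxo-4H-chromen-3-yl]-6-fluorobenzaldehyde | COc1ccc(-c2oc3cc(OC)cc(OCc4ccccc4)c3c(=O)c2-c2c(OCc3ccccc3)cc(F)c(C=O)c2OCc2ccccc2)cc1 | intermediate
13 | 2,4-bis(benzyloxy)-3-[5-(benzyloxy)-7-methoxy-2-(4-methoxyphenyl)-4-oxo-4H-chromen-3-yl]-6-fluorobenzoic acid | COc1ccc(-c2oc3cc(OC)cc(OCc4ccccc4)c3c(=O)c2-c2c(OCc3ccccc3)cc(F)c(C(=O)O)c2OCc2ccccc2)cc1 | intermediate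
14 | 2,4-bis(benzyloxy)-3-[5-(benzyloxy)-7-methoxy-2-(4-methoxyphenyl)-4-oxo-4H-chromen-3-yl]-6-fluorobenzoyl fluoride | COc1ccc(-c2oc3cc(OC)cc(OCc4ccccc4)c3c(=O)c2-c2c(OCc3ccccc3)cc(F)c(C(=O)F)c2OCc2ccccc2)cc1 | intermediate
15 | 1-[4-(benzyloxy)phenyl]-2-bromoethanone | O=C(CBr)c1ccc(OCc2ccccc2)cc1 | starting material
16 | (1S)-1-[4-(benzyloxy)phenyl]-2-bromoethanol | BrC[C@H](c1ccc(OCc2ccccc2)cc1)O | intermediate
17 | (1S)-1-[4-(benzyloxy)phenyl]-2-iodoethanol | IC[C@H](c1ccc(OCc2ccccc2)cc1)O | intermediate
18 | [(2R)-2-[4-(benzyloxy)phenyl]-2-(lithiooxy)ethyl]lithium (not isolated) | [Li]C[C@H](c1ccc(OCc2ccccc2)cc1)O[Li] | intermediate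
19 | lithium (1R)-1-[4-(benzyloxy)phenyl]-3-{2,4-bis(benzyloxy)-3-[5-(benzyloxy)-7-methoxy-2-(4-methoxyphenyl)-4-oxo-4H-chromen-3-yl]-6-fluorophenyl}-3-oxopropan-1-olate (not isolated) | COc1ccc(-c2oc3cc(OC)cc(OCc4ccccc4)c3c(=O)c2-c2c(OCc3ccccc3)cc(F)c(C(=O)C[C@H](c3ccc(OCc4ccccc4)cc3)O[Li])c2OCc2ccccc2)cc1 | intermediate
20 | (2R)-5,7-bis(benzyloxy)-6-[5-(benzyloxy)-7-methoxy-2-(4-methoxyphenyl)-4-oxo-4H-chromen-3-yl]-2-[4-(benzyloxy)phenyl]chroman-4-one | COc1ccc(-c2oc3cc(OC)cc(OCc4ccccc4)c3c(=O)c2-c2c(OCc4ccccc4)cc3c(c2OCc2ccccc2)C(=O)C[C@H](c2ccc(OCc4ccccc4)cc2)O3)cc1 | intermediate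
21 | (2R)-5,7-dihydroxy-6-[5-hydroxy-7-methoxy-2-(4-methoxyphenyl)-4-oxo-4H-chromen-3-yl]-2-(4-hydroxyphenyl)chroman-4-one | COc1ccc(-c2oc3cc(OC)cc(O)c3c(=O)c2-c2c(O)cc3c(c2O)C(=O)C[C@H](c2ccc(O)cc2)O3)cc1 | target

**Step count**

Total steps: 13. Longest linear sequence: 8 steps (1, 2, 3, 7, 8, 9, 12, 13; the branch 4, 5, 6, 7, 8, 9, 12, 13 is equally long).

**Steps most likely to fail**

Step 12 (Proposed new method). Possible failures are retro-aldol fragmentation of the lithium aldolate before the fluoride is displaced, collapse of the dianion to the styrene by loss of Li2O, or attack of the carbanion on the chromone carbonyl. The fallback uses known reactions and sets out from aldehyde 12. MeMgBr (THF, −78 °C) adds to the formyl group to give the secondary alcohol 1-{2,4-bis(benzyloxy)-3-[5-(benzyloxy)-7-methoxy-2-(4-methoxyphenyl)-4-oxo-4H-chromen-3-yl]-6-fluorophenyl}ethanol F1. Dess–Martin periodinane oxidises it to the methyl ketone F2. The enol diisopinocampheylborinate of F2 ((−)-Ipc2BCl, Et3N, Et2O, −78 °C) then adds to commercial 4-(benzyloxy)benzaldehyde in an enantioselective boron aldol reaction to give the (R)-β-hydroxy ketone F3. The (−)-reagent is expected to give the (R)-carbinol by Re-face attack, but this sense of induction is recalled rather than verified, and the antipodal reagent would be used if it proves reversed. NaH (THF, 0 °C) finally closes ring E by intramolecular fluoride displacement, and the sequence comes back to the route at 20.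

Step 7. Possible failures are stalled transmetalation or reductive elimination at a carbon–carbon bond with four ortho substituents, so that protonation of the zinc reagent and reduction of the iodide take over, or ring opening of the 3-lithioflavone to an alkynone before it is trapped by ZnCl2. In the fallback the biaryl bond is replaced by an sp3–sp2 bond made before ring C exists; it sets out from 4, 5 and 6.
- Aldehyde 4 is masked as the dioxolane 2-[2,4-bis(benzyloxy)-6-fluoro-3-iodophenyl]-1,3-dioxolane F4 (ethylene glycol, TsOH, toluene, reflux).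
- Ketone 5 is benzylated twice to 1-[2,6-bis(benzyloxy)-4-methoxyphenyl]ethanone F5 (BnBr, K2CO3, DMF).
- Pd-catalysed ketone α-arylation of F5 with F4 (Pd2(dba)3, XPhos, NaOtBu, toluene, 80 °C) gives the deoxybenzoin F6.
- MgBr2·OEt2 removes one of the two benzyl groups ortho to the ketone (chelation-assisted, ring-D ethers untouched) to give the phenol F7.
- O-aroylation with 6, Baker–Venkataraman acyl shift and cyclodehydration (K2CO3, acetone, reflux) give the dioxolane-protected 3-arylflavone F8.
- Aqueous HCl in THF unmasks the aldehyde, and the route is re-joined at 12.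

Step 13. The possible failure is over-reduction: hydrogenolysis of the benzylic C2''–O1'' bond of ring E alongside the wanted O-debenzylation. The fallback is Lewis-acid debenzylation of 20 with BCl3 and pentamethylbenzene as cation scavenger (CH2Cl2, −78 °C). This should leave the benzylic ring ether and the two methyl ethers untouched and arrives directly at 21; no new compound is made.

**Further compounds**

F1 | step 12 | 1-{2,4-bis(benzyloxy)-3-[5-(benzyloxy)-7-methoxy-2-(4-methoxyphenyl)-4-oxo-4H-chromen-3-yl]-6-fluorophenyl}ethanol | COc1ccc(-c2oc3cc(OC)cc(OCc4ccccc4)c3c(=O)c2-c2c(OCc3ccccc3)cc(F)c(C(C)O)c2OCc2ccccc2)cc1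
F2 | step 12 | 1-{2,4-bis(benzyloxy)-3-[5-(benzyloxy)-7-methoxy-2-(4-methoxyphenyl)-4-oxo-4H-chromen-3-yl]-6-fluorophenyl}ethanone | COc1ccc(-c2oc3cc(OC)cc(OCc4ccccc4)c3c(=O)c2-c2c(OCc3ccccc3)cc(F)c(C(C)=O)c2OCc2ccccc2)cc1
F3 | step 12 | (3R)-3-[4-(benzyloxy)phenyl]-1-{2,4-bis(benzyloxy)-3-[5-(benzyloxy)-7-methoxy-2-(4-methoxyphenyl)-4-oxo-4H-chromen-3-yl]-6-fluorophenyl}-3-hydroxypropan-1-one | COc1ccc(-c2oc3cc(OC)cc(OCc4ccccc4)c3c(=O)c2-c2c(OCc3ccccc3)cc(F)c(C(=O)C[C@H](c3ccc(OCc4ccccc4)cc3)O)c2OCc2ccccc2)cc1
F4 | step 7 | 2-[2,4-bis(benzyloxy)-6-fluoro-3-iodophenyl]-1,3-dioxolane | C1COC(O1)c1c(F)cc(OCc2ccccc2)c(I)c1OCc1ccccc1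
F5 | step 7 | 1-[2,6-bis(benzyloxy)-4-methoxyphenyl]ethanone | CC(=O)c1c(OCc2ccccc2)cc(OC)cc1OCc1ccccc1
F6 | step 7 | 1-[2,6-bis(benzyloxy)-4-methoxyphenyl]-2-[2,6-bis(benzyloxy)-3-(1,3-dioxolan-2-yl)-4-fluorophenyl]ethanone | COc1cc(OCc2ccccc2)c(C(=O)Cc2c(OCc3ccccc3)cc(F)c(C3OCCO3)c2OCc2ccccc2)c(OCc2ccccc2)c1
F7 | step 7 | 1-[2-(benzyloxy)-6-hydroxy-4-methoxyphenyl]-2-[2,6-bis(benzyloxy)-3-(1,3-dioxolan-2-yl)-4-fluorophenyl]ethanone | COc1cc(O)c(C(=O)Cc2c(OCc3ccccc3)cc(F)c(C3OCCO3)c2OCc2ccccc2)c(OCc2ccccc2)c1
F8 | step 7 | 5-(benzyloxy)-3-[2,6-bis(benzyloxy)-3-(1,3-dioxolan-2-yl)-4-fluorophenyl]-7-methoxy-2-(4-methoxyphenyl)-4H-chromen-4-one | COc1ccc(-c2oc3cc(OC)cc(OCc4ccccc4)c3c(=O)c2-c2c(OCc3ccccc3)cc(F)c(C3OCCO3)c2OCc2ccccc2)cc1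
F0 | step 13 | none | none
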